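**Assumptions (one line):** the SMILES has 20 consecutive carbons, the 20th being the ring carbon, so the side chain is n‑nonadecyl (C19); the target, 2‑hydroxy‑5‑methoxy‑3‑nonadecyl‑1,4‑benzoquinone (C26H44O4), has no stereocentres, so there is no enantiomer to control.

## Retrosynthetic overview
1. The hydroxyquinone comes from selective acid hydrolysis of the alkyl‑flanked methoxy group of 2,5‑dimethoxy‑3‑nonadecyl‑1,4‑benzoquinone.
2. That quinone comes from CAN oxidative demethylation of 3‑nonadecyl‑1,2,4,5‑tetramethoxybenzene, whose mirror symmetry means only one p‑quinone is possible.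
3. The aryl–alkyl bond comes from directed ortho‑lithiation of 1,2,4,5‑tetramethoxybenzene and SN2 alkylation with 1‑bromononadecane.
4. No ring is formed: the six‑membered carbocycle is bought intact and only oxidised and adjusted.

## Route

**Step 1**
Reactants: **1** 1,2,4,5‑tetramethoxybenzene; **2** 1‑bromononadecane
Product: **3** 1,2,4,5‑tetramethoxy‑3‑nonadecylbenzene
Conditions: n‑BuLi (1.1 equiv), THF, 0 °C → rt, 1 h; then HMPA (or DMPU) and **2** (0.9 equiv), 0 °C → rt, overnight
Reagents that add atoms: none beyond reactant **2** (1‑bromononadecane, CCCCCCCCCCCCCCCCCCCBr, supplies the C19 chain)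
Why: directed ortho‑metalation at the C–H flanked by two OMe groups gives a stabilised aryllithium, which undergoes SN2 alkylation with the primary bromide; a slight excess of **1** suppresses dialkylation.

**Step 2**
Reactants: **3** 1,2,4,5‑tetramethoxy‑3‑nonadecylbenzene
Product: **4** 2,5‑dimethoxy‑3‑nonadecyl‑1,4‑benzoquinone
Conditions: CAN (2.5–3 equiv), MeCN/H2O (with a little THF or CH2Cl2 for solubility), 0 °C → rt, 30 min
Reagents that add atoms: water, O (supplies the two quinone carbonyl oxygens; two OMe groups leave as MeOH)
Why: CAN oxidative demethylation of a p‑dimethoxyarene gives the p‑quinone, and both possible para modes give the same product by symmetry. Any minor 4,5‑dimethoxy‑3‑nonadecyl‑1,2‑benzoquinone by‑product is separable and, after the same hydrolysis and tautomerisation, converges on the target.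

**Step 3**
Reactants: **4** 2,5‑dimethoxy‑3‑nonadecyl‑1,4‑benzoquinone
Product: **5** Irisoquin‑C, 2‑hydroxy‑5‑methoxy‑3‑nonadecyl‑1,4‑benzoquinone
Conditions: 70% aq. HClO4, 1,4‑dioxane, rt, monitored by TLC and quenched at mono‑hydrolysis
Reagents that add atoms: water, O (replaces OMe by OH)
Why: acid‑catalysed addition–elimination (vinylogous ester hydrolysis) takes place preferentially at the 2‑OMe, which the adjacent alkyl chain twists out of conjugation, so it is more labile than the unhindered 5‑OMe; this is the selectivity I recall for the maesanin/irisoquin series, not something re‑verified here. The saturated chain is inert and the 5‑OMe survives if the reaction is stopped in time.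

## Compound list
1 | 1,2,4,5‑tetramethoxybenzene | COc1cc(OC)c(OC)cc1OC | starting material
2 | 1‑bromononadecane | CCCCCCCCCCCCCCCCCCCBr | starting material
3 | 1,2,4,5‑tetramethoxy‑3‑nonadecylbenzene | CCCCCCCCCCCCCCCCCCCc1c(OC)c(OC)cc(OC)c1OC | intermediate
4 | 2,5‑dimethoxy‑3‑nonadecyl‑1,4‑benzoquinone | CCCCCCCCCCCCCCCCCCCC1=C(OC)C(=O)C=C(OC)C1=O | intermediate
5 | Irisoquin‑C (2‑hydroxy‑5‑methoxy‑3‑nonadecyl‑1,4‑benzoquinone) | CCCCCCCCCCCCCCCCCCCC1=C(O)C(=O)C=C(OC)C1=O | target

## Summary
Total step count: 3
Longest linear sequence: 3 steps (from 1,2,4,5‑tetramethoxybenzene)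

Steps most likely to fail, with a fallback that changes the approach:
1. **Step 3** (wrong methoxy hydrolysed, or over‑hydrolysis to the dihydroxyquinone). Fallback: hydrolyse both methoxy groups to 2,5‑dihydroxy‑3‑nonadecyl‑1,4‑benzoquinone (aq. NaOH, then acid), then mono‑O‑methylate with MeOH/H2SO4, which should favour the less hindered 5‑OH.
2. **Step 1** (sluggish alkylation of the aryllithium, E2 of the long‑chain bromide, or dialkylation). Fallback: make the C–C bond by cross‑coupling instead — brominate **1** to 3‑bromo‑1,2,4,5‑tetramethoxybenzene and run a B‑alkyl Suzuki coupling with the 9‑BBN adduct of 1‑nonadecene (Pd(dppf)Cl2, base).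
3. **Step 2** (o‑quinone formation, over‑oxidation, or poor solubility of the lipophilic substrate). Fallback: attach the chain to a preformed quinone — radical decarboxylative alkylation of commercial 2,5‑dimethoxy‑1,4‑benzoquinone with eicosanoic acid (AgNO3/(NH4)2S2O8, Jacobsen–Torssell type) to give **4** directly, avoiding the arene oxidation.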